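**Target:** (E)-3-[(6R,7R)-6-(3,4-dihydroxy-2-methoxy-6-methylbenzoyloxy)-7-hydroxy-7-methyl-8-oxo-5,6,7,8-tetrahydro-1H-isochromen-3-yl]prop-2-enoic acid. Re-reading the SMILES gives 6R,7R with the C6 ester oxygen and the C7 hydroxyl cis. The route is a paper design and has not been run.

## Retrosynthetic overview

1. The last C–C bond is C7–C8: the C8 aldehyde of a 2H-pyran-3-carbaldehyde is turned into an acyl anion by a carbene catalyst and adds to the C7 methyl ketone (crossed benzoin), closing the carbocycle and setting C7 from C6.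
2. The keto aldehyde 22 comes from a nickel-catalysed sp2–sp3 coupling of bromo enal 20 (pyran ring plus acrylate) with bromide 10 (C5–C7, already carrying the aryl ester).
3. Bromide 10 comes from acyl bromide 9 and (R)-epoxide 8 (C6 from kinetic resolution); acid 5 comes from 5-methylpyrogallol.
4. Bromo enal 20 comes from bromoformylation of dihydropyranone 18, itself from cyclodehydration of a 1,3-diketone.
5. Ring order: arene (bought), pyran ring (step 10), carbocycle (step 14).

Assumption: 5-methylpyrogallol, 2-methyl-2-vinyl-1,3-dioxolane, 4-hydroxybutan-2-one and mono-tert-butyl fumarate are taken as commercial; ring numbering follows 1H-isochromene, and "ArCO" below means 4-methoxy-6-methyl-2,2-diphenyl-1,3-benzodioxole-5-carbonyl.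

## Route

**Step 1**
Reactants: 1 5-methylpyrogallol
Product: 2 6-methyl-2,2-diphenyl-1,3-benzodioxol-4-ol
Conditions: Ph2CCl2 (1.2 equiv), Ph2O, 175 °C
Reagents that add atoms: dichlorodiphenylmethane, ClC(Cl)(c1ccccc1)c1ccccc1
Why: Ketalisation of a pyrogallol can only bridge two adjacent hydroxyls, so one phenol stays free next to the position to be carboxylated.

**Step 2**
Reactants: 2 6-methyl-2,2-diphenyl-1,3-benzodioxol-4-ol
Product: 3 4-hydroxy-6-methyl-2,2-diphenyl-1,3-benzodioxole-5-carbaldehyde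
Conditions: MgCl2, Et3N, (CH2O)n, MeCN, 80 °C
Reagents that add atoms: paraformaldehyde (formaldehyde), C=O
Why: Magnesium phenoxide ortho-formylation (Casnati–Skattebøl) is ortho-specific, and the only free ortho carbon is the one between the hydroxyl and the methyl group.

**Step 3**
Reactants: 3 4-hydroxy-6-methyl-2,2-diphenyl-1,3-benzodioxole-5-carbaldehyde
Product: 4 4-methoxy-6-methyl-2,2-diphenyl-1,3-benzodioxole-5-carbaldehyde
Conditions: MeI, K2CO3, DMF, 40 °C
Reagents that add atoms: iodomethane, CI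
Why: Williamson O-methylation of the single free phenol.

**Step 4**
Reactants: 4 4-methoxy-6-methyl-2,2-diphenyl-1,3-benzodioxole-5-carbaldehyde
Product: 5 4-methoxy-6-methyl-2,2-diphenyl-1,3-benzodioxole-5-carboxylic acid
Conditions: NaClO2, NaH2PO4, 2-methylbut-2-ene, t-BuOH/H2O, rt
Reagents that add atoms: sodium chlorite, [Na+].[O-]Cl=O
Why: Pinnick oxidation takes the hindered aldehyde to the acid without touching the ketal or the electron-rich ring (hypochlorite is scavenged).

**Step 5**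
Reactants: 6 2-methyl-2-vinyl-1,3-dioxolane
Product: 7 rac-2-methyl-2-(oxiran-2-yl)-1,3-dioxolane
Conditions: mCPBA, NaHCO3, ClCH2CH2Cl, 55 °C
Reagents that add atoms: mCPBA, OOC(=O)c1cccc(Cl)c1
Why: Prilezhaev epoxidation of the terminal alkene; the ketal masks the future C7 ketone.

**Step 6**
Reactants: 7 rac-2-methyl-2-(oxiran-2-yl)-1,3-dioxolane
Product: 8 2-methyl-2-[(2R)-oxiran-2-yl]-1,3-dioxolane
Conditions: (S,S)-N,N′-bis(3,5-di-tert-butylsalicylidene)-1,2-cyclohexanediaminocobalt acetate (0.5 mol %, the enantiomer that hydrolyses the S epoxide), H2O (0.55 equiv), THF, 0 °C to rt, then distil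
Reagents that add atoms: none
Why: Jacobsen hydrolytic kinetic resolution of a terminal epoxide; the recovered R epoxide carries the future C6 stereocentre.

**Step 7**
Reactants: 5 4-methoxy-6-methyl-2,2-diphenyl-1,3-benzodioxole-5-carboxylic acid; 8 2-methyl-2-[(2R)-oxiran-2-yl]-1,3-dioxolane
Product: 10 (1S)-2-bromo-1-(2-methyl-1,3-dioxolan-2-yl)ethyl 4-methoxy-6-methyl-2,2-diphenyl-1,3-benzodioxole-5-carboxylate, via acyl bromide 9 (not isolated)
Conditions: (COBr)2, cat. DMF, CH2Cl2, 0 °C to rt, evaporate; then 8, Bu4NBr (10 mol %), PhMe, 60 °C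
Reagents that add atoms: oxalyl bromide, BrC(=O)C(=O)Br
Why: Halide-catalysed insertion of an epoxide into an acyl halide: bromide opens the CH2 terminus and the resulting alkoxide is acylated, so the hindered ester forms without touching C6 (the S label is a priority change only).

**Step 8**
Reactants: 11 4-hydroxybutan-2-one
Product: 12 4-(tert-butyldimethylsilyloxy)butan-2-one
Conditions: TBSCl, imidazole, CH2Cl2, rt
Reagents that add atoms: tert-butyldimethylsilyl chloride, CC(C)(C)[Si](C)(C)Cl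
Why: Silylation stops retro-aldol and elimination of the β-hydroxy ketone in the enolate step.

**Step 9**
Reactants: 12 4-(tert-butyldimethylsilyloxy)butan-2-one; 13 (E)-4-tert-butoxy-4-oxobut-2-enoic acid
Product: 16 tert-butyl (E)-8-(tert-butyldimethylsilyloxy)-4,6-dioxooct-2-enoate, via lithium enolate 14 (not isolated), via acyl imidazolide 15 (not isolated)
Conditions: 12 (2.2 equiv), LiN(SiMe3)2 (2.2 equiv), THF, −78 °C; 13 pre-activated with CDI (THF, rt) added at −78 °C, then −30 °C; aq. NH4Cl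
Reagents that add atoms: none
Why: Claisen-type C-acylation of the kinetic methyl enolate by an acyl imidazolide gives the 1,3-diketone; the second equivalent of enolate deprotonates the product.

**Step 10**
Reactants: 16 tert-butyl (E)-8-(tert-butyldimethylsilyloxy)-4,6-dioxooct-2-enoate
Product: 18 tert-butyl (E)-3-(4-oxo-5,6-dihydro-4H-pyran-2-yl)prop-2-enoate, via hydroxy diketone 17 (not isolated)
Conditions: 48% aq. HF, MeCN, 0 °C to rt; then PPTS (cat.), PhMe, 70 °C
Reagents that add atoms: none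
Why: Desilylation, then hemiketalisation of the δ-hydroxy 1,3-diketone and dehydration to the vinylogous ester (cyclodehydration); this forms the pyran ring.

**Step 11**
Reactants: 18 tert-butyl (E)-3-(4-oxo-5,6-dihydro-4H-pyran-2-yl)prop-2-enoate
Product: 20 tert-butyl (E)-3-(4-bromo-5-formyl-6H-pyran-2-yl)prop-2-enoate, via iminium bromide 19 (not isolated)
Conditions: PBr3, DMF, CHCl3, 0 to 45 °C; aq. NaOAc, 0 °C
Reagents that add atoms: N,N-dimethylformamide, CN(C)C=O; phosphorus tribromide, BrP(Br)Br; water, O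
Why: Vilsmeier–Haack–Arnold bromoformylation of a cyclic ketone at its only α-CH2 gives the β-bromo enal, with bromine and formyl cis because both sit on the ring alkene.

**Step 12**
Reactants: 20 tert-butyl (E)-3-(4-bromo-5-formyl-6H-pyran-2-yl)prop-2-enoate; 10 (1S)-2-bromo-1-(2-methyl-1,3-dioxolan-2-yl)ethyl 4-methoxy-6-methyl-2,2-diphenyl-1,3-benzodioxole-5-carboxylate
Product: 21 tert-butyl (E)-3-[4-[(2R)-2-(ArCO-oxy)-2-(2-methyl-1,3-dioxolan-2-yl)ethyl]-5-formyl-6H-pyran-2-yl]prop-2-enoate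
Conditions: NiBr2·glyme (10 mol %), 4,4′-di-tert-butyl-2,2′-bipyridine (10 mol %), NaI (25 mol %), Mn powder (2 equiv), DMPU, 35 °C
Reagents that add atoms: none
Why: Nickel-catalysed reductive cross-electrophile coupling (Weix type) of an alkenyl bromide with a primary alkyl bromide; the alkyl radical is captured at nickel and reductive elimination should outrun loss of the β-acyloxy group, and C6 is not involved.

**Step 13**
Reactants: 21 tert-butyl (E)-3-[4-[(2R)-2-(ArCO-oxy)-2-(2-methyl-1,3-dioxolan-2-yl)ethyl]-5-formyl-6H-pyran-2-yl]prop-2-enoate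
Product: 22 tert-butyl (E)-3-[4-[(2R)-2-(ArCO-oxy)-3-oxobutyl]-5-formyl-6H-pyran-2-yl]prop-2-enoate
Conditions: TsOH·H2O (0.2 equiv), acetone/H2O 10:1, 45 °C
Reagents that add atoms: water, O
Why: Mild acetal hydrolysis frees the methyl ketone while the tert-butyl ester, the catechol ketal and the vinylogous formate survive.

**Step 14**
Reactants: 22 tert-butyl (E)-3-[4-[(2R)-2-(ArCO-oxy)-3-oxobutyl]-5-formyl-6H-pyran-2-yl]prop-2-enoate
Product: 23 tert-butyl (E)-3-[(6R,7R)-6-(ArCO-oxy)-7-hydroxy-7-methyl-8-oxo-5,6,7,8-tetrahydro-1H-isochromen-3-yl]prop-2-enoate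
Conditions: 2-(pentafluorophenyl)-6,7-dihydro-5H-pyrrolo[2,1-c][1,2,4]triazol-2-ium tetrafluoroborate (15 mol %), i-Pr2NEt (15 mol %), PhMe, 4 Å MS, 25 °C
Reagents that add atoms: none
Why: Carbene-catalysed intramolecular crossed aldehyde–ketone benzoin: the Breslow acyl anion at C8 adds to the C7 ketone in a chair-like six-membered transition state with the C6 aroyloxy group anti to the incoming carbon and the methyl equatorial (polar Felkin–Anh), giving the 6,7-cis product (7R), which should also be the more stable isomer under the reversible conditions.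

**Step 15**
Reactants: 23 tert-butyl (E)-3-[(6R,7R)-6-(ArCO-oxy)-7-hydroxy-7-methyl-8-oxo-5,6,7,8-tetrahydro-1H-isochromen-3-yl]prop-2-enoate
Product: 24 (E)-3-[(6R,7R)-6-(3,4-dihydroxy-2-methoxy-6-methylbenzoyloxy)-7-hydroxy-7-methyl-8-oxo-5,6,7,8-tetrahydro-1H-isochromen-3-yl]prop-2-enoic acid
Conditions: TFA/CH2Cl2/H2O 10:10:1, 1,3-dimethoxybenzene, 0 °C to rt
Reagents that add atoms: none
Why: One acidolysis removes the diphenylmethylene ketal (as benzophenone) and the tert-butyl ester (as isobutene) without base, which the C6 ester/C5–H arrangement would not tolerate.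

## Compound list

1 | 5-methylpyrogallol | Cc1cc(O)c(O)c(O)c1 | starting material
2 | 6-methyl-2,2-diphenyl-1,3-benzodioxol-4-ol | Cc1cc(O)c2OC(c3ccccc3)(c3ccccc3)Oc2c1 | intermediate
3 | 4-hydroxy-6-methyl-2,2-diphenyl-1,3-benzodioxole-5-carbaldehyde | Cc1cc2OC(c3ccccc3)(c3ccccc3)Oc2c(O)c1C=O | intermediate
4 | 4-methoxy-6-methyl-2,2-diphenyl-1,3-benzodioxole-5-carbaldehyde | Cc1cc2OC(c3ccccc3)(c3ccccc3)Oc2c(OC)c1C=O | intermediate
5 | 4-methoxy-6-methyl-2,2-diphenyl-1,3-benzodioxole-5-carboxylic acid | Cc1cc2OC(c3ccccc3)(c3ccccc3)Oc2c(OC)c1C(=O)O | intermediate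
6 | 2-methyl-2-vinyl-1,3-dioxolane | C=CC1(C)OCCO1 | starting material
7 | rac-2-methyl-2-(oxiran-2-yl)-1,3-dioxolane | CC1(OCCO1)C1CO1 | intermediate
8 | 2-methyl-2-[(2R)-oxiran-2-yl]-1,3-dioxolane | CC1(OCCO1)[C@H]1CO1 | intermediate
9 | 4-methoxy-6-methyl-2,2-diphenyl-1,3-benzodioxole-5-carbonyl bromide | Cc1cc2OC(c3ccccc3)(c3ccccc3)Oc2c(OC)c1C(=O)Br | intermediate
10 | (1S)-2-bromo-1-(2-methyl-1,3-dioxolan-2-yl)ethyl 4-methoxy-6-methyl-2,2-diphenyl-1,3-benzodioxole-5-carboxylate | BrC[C@@H](OC(=O)c1c(C)cc2OC(c3ccccc3)(c3ccccc3)Oc2c1OC)C1(C)OCCO1 | intermediate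
11 | 4-hydroxybutan-2-one | CC(=O)CCO | starting material
12 | 4-(tert-butyldimethylsilyloxy)butan-2-one | CC(=O)CCO[Si](C)(C)C(C)(C)C | intermediate
13 | (E)-4-tert-butoxy-4-oxobut-2-enoic acid (mono-tert-butyl fumarate) | OC(=O)/C=C/C(=O)OC(C)(C)C | starting material
14 | lithium 4-(tert-butyldimethylsilyloxy)but-1-en-2-olate | [Li+].[O-]C(=C)CCO[Si](C)(C)C(C)(C)C | intermediate
15 | tert-butyl (E)-4-(imidazol-1-yl)-4-oxobut-2-enoate | CC(C)(C)OC(=O)/C=C/C(=O)n1ccnc1 | intermediate
16 | tert-butyl (E)-8-(tert-butyldimethylsilyloxy)-4,6-dioxooct-2-enoate | CC(C)(C)OC(=O)/C=C/C(=O)CC(=O)CCO[Si](C)(C)C(C)(C)C | intermediate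
17 | tert-butyl (E)-8-hydroxy-4,6-dioxooct-2-enoate | CC(C)(C)OC(=O)/C=C/C(=O)CC(=O)CCO | intermediate
18 | tert-butyl (E)-3-(4-oxo-5,6-dihydro-4H-pyran-2-yl)prop-2-enoate | CC(C)(C)OC(=O)/C=C/C1=CC(=O)CCO1 | intermediate
19 | [4-bromo-6-[(E)-3-tert-butoxy-3-oxoprop-1-enyl]-2H-pyran-3-yl]methylidene-dimethylammonium bromide | CC(C)(C)OC(=O)/C=C/C1=CC(Br)=C(C=[N+](C)C)CO1.[Br-] | intermediate
20 | tert-butyl (E)-3-(4-bromo-5-formyl-6H-pyran-2-yl)prop-2-enoate | CC(C)(C)OC(=O)/C=C/C1=CC(Br)=C(C=O)CO1 | intermediate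
21 | tert-butyl (E)-3-[4-[(2R)-2-(ArCO-oxy)-2-(2-methyl-1,3-dioxolan-2-yl)ethyl]-5-formyl-6H-pyran-2-yl]prop-2-enoate | CC(C)(C)OC(=O)/C=C/C1=CC(C[C@@H](OC(=O)c2c(C)cc3OC(c4ccccc4)(c4ccccc4)Oc3c2OC)C2(C)OCCO2)=C(C=O)CO1 | intermediate
22 | tert-butyl (E)-3-[4-[(2R)-2-(ArCO-oxy)-3-oxobutyl]-5-formyl-6H-pyran-2-yl]prop-2-enoate | CC(C)(C)OC(=O)/C=C/C1=CC(C[C@@H](OC(=O)c2c(C)cc3OC(c4ccccc4)(c4ccccc4)Oc3c2OC)C(C)=O)=C(C=O)CO1 | intermediate
23 | tert-butyl (E)-3-[(6R,7R)-6-(ArCO-oxy)-7-hydroxy-7-methyl-8-oxo-5,6,7,8-tetrahydro-1H-isochromen-3-yl]prop-2-enoate | COc1c2OC(c3ccccc3)(c3ccccc3)Oc2cc(C)c1C(=O)O[C@@H]1CC2=C(COC(/C=C/C(=O)OC(C)(C)C)=C2)C(=O)[C@]1(C)O | intermediate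
24 | (E)-3-[(6R,7R)-6-(3,4-dihydroxy-2-methoxy-6-methylbenzoyloxy)-7-hydroxy-7-methyl-8-oxo-5,6,7,8-tetrahydro-1H-isochromen-3-yl]prop-2-enoic acid | COc1c(O)c(O)cc(C)c1C(=O)O[C@@H]1CC2=C(COC(/C=C/C(=O)O)=C2)C(=O)[C@]1(C)O | target

## Step count and risks

Total: 15 steps. Longest linear sequence: 9 steps (1, 2, 3, 4, 7, 12, 13, 14, 15).

**Step 14 (benzoin ring closure), the most likely to fail.** The aldehyde is a vinylogous formate, so the Breslow intermediate may form slowly. Base can deprotonate C5 and expel the C6 carboxylate. The cis/trans ratio rests on substrate control alone. The fallback makes the carbocycle with a free C6 hydroxyl and puts the ester on last. It sets out from epoxide 8: bromotriethylsilane opens it at CH2 to give [(1S)-2-bromo-1-(2-methyl-1,3-dioxolan-2-yl)ethoxy]triethylsilane F1. The nickel/manganese coupling of step 12 with 20 gives the coupled silyl ether F2. Aqueous TsOH removes ketal and silyl group to give the hydroxy keto aldehyde F3 (in equilibrium with its lactol). The same triazolium catalyst then closes the ring to the cis-diol F4, where no leaving group sits at C6. Selective acylation of the secondary hydroxyl of F4 with acyl bromide 9 (DMAP, 2,6-lutidine) comes back to the route at 23.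

**Step 12 (reductive coupling).** The β-acyloxy alkyl bromide may eliminate, and the alkyl radical may add to the acrylate. The fallback uses the epoxide itself as electrophile and forms the ester after the C–C bond. It sets out from 20: trimethyl orthoformate and PPTS give the dimethyl acetal F5, so no lactol can form later. Nickel/bipyridine with NaI, Et3N·HCl and Mn opens epoxide 8 at its CH2 terminus to give the alcohol F6. Acylation of F6 with acyl bromide 9 gives the ester F7. Aqueous acid cleaves acetal and ketal together, and the sequence comes back to the route at 22.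

**Step 11 (bromoformylation).** The vinylogous ester may be formylated at its own α-carbon (the ring CH) instead of at the CH2, and HBr may cut the tert-butyl ester. The fallback fixes the site first under neutral conditions. It sets out from 18: N,N-dimethylformamide dimethyl acetal condenses only at the CH2 to give the enaminone F8. Oxalyl bromide converts F8 into the same iminium bromide 19, whose hydrolysis comes back to the route at 20.

## Further compounds

F1 | step 14 | [(1S)-2-bromo-1-(2-methyl-1,3-dioxolan-2-yl)ethoxy]triethylsilane | BrC[C@@H](O[Si](CC)(CC)CC)C1(C)OCCO1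
F2 | step 14 | tert-butyl (E)-3-[5-formyl-4-[(2R)-2-(2-methyl-1,3-dioxolan-2-yl)-2-(triethylsilyloxy)ethyl]-6H-pyran-2-yl]prop-2-enoate | CC(C)(C)OC(=O)/C=C/C1=CC(C[C@@H](O[Si](CC)(CC)CC)C2(C)OCCO2)=C(C=O)CO1
F3 | step 14 | tert-butyl (E)-3-[5-formyl-4-[(2R)-2-hydroxy-3-oxobutyl]-6H-pyran-2-yl]prop-2-enoate | CC(C)(C)OC(=O)/C=C/C1=CC(C[C@@H](O)C(C)=O)=C(C=O)CO1
F4 | step 14 | tert-butyl (E)-3-[(6R,7R)-6,7-dihydroxy-7-methyl-8-oxo-5,6,7,8-tetrahydro-1H-isochromen-3-yl]prop-2-enoate | O[C@@H]1CC2=C(COC(/C=C/C(=O)OC(C)(C)C)=C2)C(=O)[C@]1(C)O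
F5 | step 12 | tert-butyl (E)-3-[4-bromo-5-(dimethoxymethyl)-6H-pyran-2-yl]prop-2-enoate | CC(C)(C)OC(=O)/C=C/C1=CC(Br)=C(C(OC)OC)CO1
F6 | step 12 | tert-butyl (E)-3-[5-(dimethoxymethyl)-4-[(2R)-2-hydroxy-2-(2-methyl-1,3-dioxolan-2-yl)ethyl]-6H-pyran-2-yl]prop-2-enoate | CC(C)(C)OC(=O)/C=C/C1=CC(C[C@@H](O)C2(C)OCCO2)=C(C(OC)OC)CO1
F7 | step 12 | tert-butyl (E)-3-[4-[(2R)-2-(ArCO-oxy)-2-(2-methyl-1,3-dioxolan-2-yl)ethyl]-5-(dimethoxymethyl)-6H-pyran-2-yl]prop-2-enoate | CC(C)(C)OC(=O)/C=C/C1=CC(C[C@@H](OC(=O)c2c(C)cc3OC(c4ccccc4)(c4ccccc4)Oc3c2OC)C2(C)OCCO2)=C(C(OC)OC)CO1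
F8 | step 11 | tert-butyl (E)-3-[(5E)-5-(dimethylaminomethylidene)-4-oxo-5,6-dihydro-4H-pyran-2-yl]prop-2-enoate | CC(C)(C)OC(=O)/C=C/C1=CC(=O)/C(=C/N(C)C)CO1
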